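**Retrosynthetic overview**

- The strategy rests on ring C (the pyranone). Its carbonyl carbon C4 stands alone between C4a of ring A and the C3–C2 unit, and O1 sits on C8a, ortho to C4a. Ring C therefore divides into an ortho-iodophenol, CO and an aryl alkyne.
- Target ⇒ (debenzylation, desilylation) protected (2S)-flavanone ⇒ (C4 reoxidation, asymmetric hydrogenation of C2=C3) flavone ⇒ 5-(benzyloxy)-2-iodophenol + CO + (3S)-6-ethynylchroman.
- Ethynylchroman ⇒ 6-bromochroman (Sonogashira). Its C3 centre comes from Jacobsen epoxidation of the 2H-chromene and hydride opening at C4. The chromene comes from an aryl 1,1-dimethylpropargyl ether by Claisen rearrangement.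
- Ring order: ring A and ring B (the benzene ring of the chroman) are bought as benzenes. Ring D (the dimethyl-dihydropyran) is closed first, ring C last.

Key step: step 10

Remark: the facial sense of the chiral ruthenium carbene catalyst on flavone 18 is assumed. The (R,R) ligand salt is written in step 11, and its enantiomer is used instead if it turns out to lead to 2R.

**Route**

Step 1
Reactants: 1 2-(benzyloxy)phenol
Product: 2 2-(benzyloxy)-4-bromophenol
Conditions: NBS, MeCN, 0 °C to rt
Reagents that add atoms: N-bromosuccinimide, O=C1CCC(=O)N1Br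
Why: Electrophilic aromatic bromination, in which the free hydroxyl is the stronger director, so bromine should enter para to it, the ortho isomer being removed by chromatography.

Step 2
Reactants: 2 2-(benzyloxy)-4-bromophenol; 3 3-chloro-3-methylbut-1-yne
Product: 4 2-(benzyloxy)-4-bromo-1-[(2-methylbut-3-yn-2-yl)oxy]benzene
Conditions: DBU, CuCl2 (cat.), MeCN, 0 °C
Reagents that add atoms: none
Why: Copper-catalysed O-propargylation of a phenol with a tertiary propargylic chloride, which should give the 1,1-dimethylpropargyl aryl ether without C-alkylation.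

Step 3
Reactants: 4 2-(benzyloxy)-4-bromo-1-[(2-methylbut-3-yn-2-yl)oxy]benzene
Product: 6 8-(benzyloxy)-6-bromo-2,2-dimethyl-2H-chromene, via ortho-allenylphenol 5 (not isolated)
Conditions: N,N-diethylaniline, 190 °C
Reagents that add atoms: none
Why: Aromatic propargyl Claisen rearrangement to the only free ortho carbon gives the allenylphenol, which by 1,5-hydrogen shift and 6π oxa-electrocyclisation should close ring D as the 2,2-dimethyl-2H-pyran.

Step 4
Reactants: 6 8-(benzyloxy)-6-bromo-2,2-dimethyl-2H-chromene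
Product: 7 (3S,4S)-8-(benzyloxy)-6-bromo-3,4-epoxy-2,2-dimethylchroman
Conditions: (S,S)-Mn(salen)Cl (Jacobsen catalyst, the chloride complex of trivalent manganese with (S,S)-N,N'-bis(3,5-di-tert-butylsalicylidene)cyclohexane-1,2-diamine, cat.), NaOCl (aq., pH 11.3), 4-phenylpyridine N-oxide (cat.), CH2Cl2, 0 °C
Reagents that add atoms: sodium hypochlorite, [Na+].[O-]Cl
Why: Jacobsen–Katsuki epoxidation of a cis, aryl-conjugated 2,2-dimethylchromene, the best substrate class for this catalyst, in which the (S,S) ligand should deliver oxygen to the face that gives the (3S,4S) oxide and so set C3.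

Step 5
Reactants: 7 (3S,4S)-8-(benzyloxy)-6-bromo-3,4-epoxy-2,2-dimethylchroman
Product: 8 (3S)-8-(benzyloxy)-6-bromo-2,2-dimethylchroman-3-ol
Conditions: LiAlH4, THF, 0 °C
Reagents that add atoms: none
Why: SN2 hydride opening of the epoxide at the benzylic C4, which is activated and far less hindered than C3 next to the quaternary C2, so the C3–O bond is untouched, C3 stays S, and the aryl bromide should survive at this temperature.

Step 6
Reactants: 8 (3S)-8-(benzyloxy)-6-bromo-2,2-dimethylchroman-3-ol
Product: 9 (3S)-8-(benzyloxy)-6-bromo-3-(tert-butyldimethylsilyloxy)-2,2-dimethylchroman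
Conditions: TBSOTf, 2,6-lutidine, CH2Cl2, 0 °C
Reagents that add atoms: tert-butyldimethylsilyl trifluoromethanesulfonate, CC(C)(C)[Si](C)(C)OS(=O)(=O)C(F)(F)F
Why: Silylation of a hindered secondary alcohol with the reactive silyl triflate and a non-nucleophilic base, which keeps this alcohol out of the later C4 oxidation.

Step 7
Reactants: 9 (3S)-8-(benzyloxy)-6-bromo-3-(tert-butyldimethylsilyloxy)-2,2-dimethylchroman; 10 ethynyltrimethylsilane
Product: 11 (3S)-8-(benzyloxy)-3-(tert-butyldimethylsilyloxy)-2,2-dimethyl-6-[(trimethylsilyl)ethynyl]chroman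
Conditions: PdCl2(PhCN)2 (cat.), P(t-Bu)3·HBF4 (cat.), CuI (cat.), i-Pr2NH, dioxane, rt to 50 °C
Reagents that add atoms: none
Why: Sonogashira coupling, in which the bulky electron-rich phosphine lets the electron-rich aryl bromide undergo oxidative addition under mild conditions and the silyl cap prevents double coupling.

Step 8
Reactants: 11 (3S)-8-(benzyloxy)-3-(tert-butyldimethylsilyloxy)-2,2-dimethyl-6-[(trimethylsilyl)ethynyl]chroman
Product: 12 (3S)-8-(benzyloxy)-3-(tert-butyldimethylsilyloxy)-6-ethynyl-2,2-dimethylchroman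
Conditions: K2CO3 (cat.), MeOH/THF, rt
Reagents that add atoms: none
Why: Base-catalysed methanolysis of the alkynyl C–Si bond (protodesilylation), which should leave the hindered alkyl silyl ether and the benzyl ether untouched.

Step 9
Reactants: 13 3-(benzyloxy)phenol
Product: 14 5-(benzyloxy)-2-iodophenol
Conditions: I2, NaHCO3, THF/H2O, 0 °C
Reagents that add atoms: iodine, II
Why: Electrophilic iodination of the phenoxide, in which iodine should enter ortho to the hydroxyl and para to the benzyloxy group, the least hindered doubly activated position, with the isomer iodinated para to the hydroxyl removed by chromatography.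

Step 10
Reactants: 14 5-(benzyloxy)-2-iodophenol; 15 carbon monoxide; 12 (3S)-8-(benzyloxy)-3-(tert-butyldimethylsilyloxy)-6-ethynyl-2,2-dimethylchroman
Product: 18 7-(benzyloxy)-2-[(3S)-8-(benzyloxy)-3-(tert-butyldimethylsilyloxy)-2,2-dimethylchroman-6-yl]-4H-chromen-4-one, via ortho-hydroxyaryl ynone 16 (not isolated), via beta-diethylamino enone 17 (not isolated)
Conditions: PdCl2(PPh3)2 (cat.), CO (20 atm), Et2NH, 120 °C
Reagents that add atoms: none
Why: Oxidative addition of the C–I bond of 14 to zerovalent palladium (formed in situ from PdCl2(PPh3)2) and CO insertion give an aroyl complex of divalent palladium (bond C4a–C4), and transfer of the amine-deprotonated alkyne 12 followed by reductive elimination forms C4–C3 of ynone 16. Diethylamine then adds to the ynone in conjugate fashion to give enaminone 17, and the ortho phenol displaces the amine by addition–elimination, forming O1–C2. The closest known reaction type is the palladium-catalysed carbonylative Sonogashira coupling and cyclisation of ortho-iodophenols with terminal alkynes to flavones. Ring C is closed in a net 6-endo-dig mode with respect to the ynone. No stereocentre is formed, and the silyloxy centre of ring D is remote and untouched. The step needs carbonylative rather than direct alkynylation, which CO pressure and the electron-rich aroyl-forming iodide should secure, and six-membered (flavone) rather than five-membered (aurone) closure, which the secondary amine secures through the enaminone.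

Step 11
Reactants: 18 7-(benzyloxy)-2-[(3S)-8-(benzyloxy)-3-(tert-butyldimethylsilyloxy)-2,2-dimethylchroman-6-yl]-4H-chromen-4-one
Product: 19 (2S,4S)-7-(benzyloxy)-2-[(3S)-8-(benzyloxy)-3-(tert-butyldimethylsilyloxy)-2,2-dimethylchroman-6-yl]chroman-4-ol
Conditions: Ru(cod)(2-methylallyl)2 (cat.), (R,R)-SINpEt·HBF4 (1,3-bis[(1R)-1-(naphthalen-1-yl)ethyl]-4,5-dihydroimidazolium tetrafluoroborate, cat.), KOt-Bu (cat.), H2 (120 bar), toluene, rt
Reagents that add atoms: none
Why: Asymmetric hydrogenation of the flavone C2=C3 bond with a chiral ruthenium N-heterocyclic carbene catalyst, in which the ligand selects the face of the flat pyranone and so sets C2 as S without influence from the distant C3 centre of ring D, while the C4 carbonyl is expected to be reduced as well (cis alcohol), which is of no consequence.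

Step 12
Reactants: 19 (2S,4S)-7-(benzyloxy)-2-[(3S)-8-(benzyloxy)-3-(tert-butyldimethylsilyloxy)-2,2-dimethylchroman-6-yl]chroman-4-ol
Product: 20 (2S)-7-(benzyloxy)-2-[(3S)-8-(benzyloxy)-3-(tert-butyldimethylsilyloxy)-2,2-dimethylchroman-6-yl]chroman-4-one
Conditions: Dess–Martin periodinane, CH2Cl2, rt
Reagents that add atoms: none
Why: Dess–Martin oxidation of the secondary benzylic alcohol back to the C4 ketone under non-basic conditions, so that C2 cannot epimerise by retro-oxa-Michael opening, and any flavanone already present in the crude material of step 11 passes through unchanged.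

Step 13
Reactants: 20 (2S)-7-(benzyloxy)-2-[(3S)-8-(benzyloxy)-3-(tert-butyldimethylsilyloxy)-2,2-dimethylchroman-6-yl]chroman-4-one
Product: 21 (2S)-7-(benzyloxy)-2-[(3S)-8-(benzyloxy)-3-hydroxy-2,2-dimethylchroman-6-yl]chroman-4-one
Conditions: HF·pyridine, THF, 0 °C to rt
Reagents that add atoms: none
Why: Acidic fluoride cleavage of the silyl ether, chosen over basic fluoride sources because the flavanone C2 centre is prone to base-induced ring opening.

Step 14
Reactants: 21 (2S)-7-(benzyloxy)-2-[(3S)-8-(benzyloxy)-3-hydroxy-2,2-dimethylchroman-6-yl]chroman-4-one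
Product: 22 (2S)-7-hydroxy-2-[(3S)-3,8-dihydroxy-2,2-dimethylchroman-6-yl]chroman-4-one
Conditions: H2 (1 atm), Pd/C (cat.), EtOAc/MeOH, rt
Reagents that add atoms: none
Why: Hydrogenolysis of the two aryl benzyl ethers over palladium under neutral conditions, which should leave the ketone, the C2–O1 bond and both stereocentres intact if stopped at full conversion.

**Compound list**

1 | 2-(benzyloxy)phenol | Oc1ccccc1OCc1ccccc1 | starting material
2 | 2-(benzyloxy)-4-bromophenol | Oc1ccc(Br)cc1OCc1ccccc1 | intermediate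
3 | 3-chloro-3-methylbut-1-yne | CC(C)(Cl)C#C | starting material
4 | 2-(benzyloxy)-4-bromo-1-[(2-methylbut-3-yn-2-yl)oxy]benzene | C#CC(C)(C)Oc1ccc(Br)cc1OCc1ccccc1 | intermediate
5 | 2-(benzyloxy)-4-bromo-6-(3-methylbuta-1,2-dien-1-yl)phenol (ortho-allenylphenol) | CC(C)=C=Cc1cc(Br)cc(OCc2ccccc2)c1O | intermediate
6 | 8-(benzyloxy)-6-bromo-2,2-dimethyl-2H-chromene | CC1(C)C=Cc2cc(Br)cc(OCc3ccccc3)c2O1 | intermediate
7 | (3S,4S)-8-(benzyloxy)-6-bromo-3,4-epoxy-2,2-dimethylchroman | CC1(C)Oc2c(OCc3ccccc3)cc(Br)cc2[C@H]4[C@@H]1O4 | intermediate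
8 | (3S)-8-(benzyloxy)-6-bromo-2,2-dimethylchroman-3-ol | CC1(C)Oc2c(OCc3ccccc3)cc(Br)cc2C[C@@H]1O | intermediate
9 | (3S)-8-(benzyloxy)-6-bromo-3-(tert-butyldimethylsilyloxy)-2,2-dimethylchroman | CC1(C)Oc2c(OCc3ccccc3)cc(Br)cc2C[C@@H]1O[Si](C)(C)C(C)(C)C | intermediate
10 | ethynyltrimethylsilane | C#C[Si](C)(C)C | starting material
11 | (3S)-8-(benzyloxy)-3-(tert-butyldimethylsilyloxy)-2,2-dimethyl-6-[(trimethylsilyl)ethynyl]chroman | CC1(C)Oc2c(OCc3ccccc3)cc(C#C[Si](C)(C)C)cc2C[C@@H]1O[Si](C)(C)C(C)(C)C | intermediate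
12 | (3S)-8-(benzyloxy)-3-(tert-butyldimethylsilyloxy)-6-ethynyl-2,2-dimethylchroman | CC1(C)Oc2c(OCc3ccccc3)cc(C#C)cc2C[C@@H]1O[Si](C)(C)C(C)(C)C | intermediate
13 | 3-(benzyloxy)phenol | Oc1cccc(OCc2ccccc2)c1 | starting material
14 | 5-(benzyloxy)-2-iodophenol | Oc1cc(OCc2ccccc2)ccc1I | intermediate
15 | carbon monoxide | [C-]#[O+] | starting material
16 | 1-[4-(benzyloxy)-2-hydroxyphenyl]-3-[(3S)-8-(benzyloxy)-3-(tert-butyldimethylsilyloxy)-2,2-dimethylchroman-6-yl]prop-2-yn-1-one | CC1(C)Oc2c(OCc3ccccc3)cc(C#CC(=O)c3ccc(OCc4ccccc4)cc3O)cc2C[C@@H]1O[Si](C)(C)C(C)(C)C | intermediate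
17 | 1-[4-(benzyloxy)-2-hydroxyphenyl]-3-[(3S)-8-(benzyloxy)-3-(tert-butyldimethylsilyloxy)-2,2-dimethylchroman-6-yl]-3-(diethylamino)prop-2-en-1-one (double-bond geometry not defined) | CC1(C)Oc2c(OCc3ccccc3)cc(C(=CC(=O)c3ccc(OCc4ccccc4)cc3O)N(CC)CC)cc2C[C@@H]1O[Si](C)(C)C(C)(C)C | intermediate
18 | 7-(benzyloxy)-2-[(3S)-8-(benzyloxy)-3-(tert-butyldimethylsilyloxy)-2,2-dimethylchroman-6-yl]-4H-chromen-4-one | CC1(C)Oc2c(OCc3ccccc3)cc(-c4cc(=O)c5ccc(OCc6ccccc6)cc5o4)cc2C[C@@H]1O[Si](C)(C)C(C)(C)C | intermediate
19 | (2S,4S)-7-(benzyloxy)-2-[(3S)-8-(benzyloxy)-3-(tert-butyldimethylsilyloxy)-2,2-dimethylchroman-6-yl]chroman-4-ol (2,4-cis) | CC1(C)Oc2c(OCc3ccccc3)cc([C@@H]4C[C@H](O)c5ccc(OCc6ccccc6)cc5O4)cc2C[C@@H]1O[Si](C)(C)C(C)(C)C | intermediate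
20 | (2S)-7-(benzyloxy)-2-[(3S)-8-(benzyloxy)-3-(tert-butyldimethylsilyloxy)-2,2-dimethylchroman-6-yl]chroman-4-one | CC1(C)Oc2c(OCc3ccccc3)cc([C@@H]4CC(=O)c5ccc(OCc6ccccc6)cc5O4)cc2C[C@@H]1O[Si](C)(C)C(C)(C)C | intermediate
21 | (2S)-7-(benzyloxy)-2-[(3S)-8-(benzyloxy)-3-hydroxy-2,2-dimethylchroman-6-yl]chroman-4-one | CC1(C)Oc2c(OCc3ccccc3)cc([C@@H]4CC(=O)c5ccc(OCc6ccccc6)cc5O4)cc2C[C@@H]1O | intermediate
22 | (2S)-7-hydroxy-2-[(3S)-3,8-dihydroxy-2,2-dimethylchroman-6-yl]chroman-4-one | CC1(C)Oc2c(O)cc([C@@H]3CC(=O)c4ccc(O)cc4O3)cc2C[C@@H]1O | target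

**Step count and risks**

Total step count: 14. Longest linear sequence: 13 steps (steps 1 to 8, then 10 to 14); the iodophenol branch is step 9.

Most likely to fail:

1. Step 10. CO insertion may lose to direct alkynylation of the aryl–palladium species, the aroyl–palladium intermediate may be captured by diethylamine, the ynone may close 5-exo, or the alkyne may oligomerise at 120 °C. The fallback brings in the carbonyl carbon as an aldehyde instead of CO gas; it sets out from alkyne 12 and comes back at flavone 18. Commercial 4-(benzyloxy)-2-hydroxybenzaldehyde is O-allylated (allyl bromide, K2CO3, DMF) to 2-(allyloxy)-4-(benzyloxy)benzaldehyde F1. The lithium acetylide of 12 (n-BuLi, THF, −78 °C) is added to it to give 1-[2-(allyloxy)-4-(benzyloxy)phenyl]-3-[(3S)-8-(benzyloxy)-3-(tert-butyldimethylsilyloxy)-2,2-dimethylchroman-6-yl]prop-2-yn-1-ol F2 as a mixture of carbinol epimers. MnO2 in CH2Cl2 should oxidise this to 1-[2-(allyloxy)-4-(benzyloxy)phenyl]-3-[(3S)-8-(benzyloxy)-3-(tert-butyldimethylsilyloxy)-2,2-dimethylchroman-6-yl]prop-2-yn-1-one F3. Pd(PPh3)4 (cat.) with morpholine in THF then removes the allyl group, and the freed phenol 16, in the presence of the same secondary amine, should close 6-endo through the enaminone to 18.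

2. Step 11. Facial selectivity may be poor on this heavily substituted flavone, the reduction may stall, or benzene rings may be partly saturated at high hydrogen pressure. The fallback sets C2 by C–C bond formation, an asymmetric conjugate addition of an arylboronic acid to a chromone; it sets out from bromide 9 and comes back at flavanone 20, so that steps 13 and 14 follow. Bromine–lithium exchange on 9 (n-BuLi, THF, −78 °C), B(Oi-Pr)3 and mild aqueous work-up give [(3S)-8-(benzyloxy)-3-(tert-butyldimethylsilyloxy)-2,2-dimethylchroman-6-yl]boronic acid F4. Separately, commercial 1-[4-(benzyloxy)-2-hydroxyphenyl]ethanone is condensed with N,N-dimethylformamide dimethyl acetal to (E)-1-[4-(benzyloxy)-2-hydroxyphenyl]-3-(dimethylamino)prop-2-en-1-one F5, which aqueous HCl in CH2Cl2 closes to 7-(benzyloxy)-4H-chromen-4-one F6. Pd(OCOCF3)2 with the antipode of 4-tert-butyl-2-(pyridin-2-yl)-4,5-dihydrooxazole that leads to 2S, NH4PF6 and water in 1,2-dichloroethane at 60 °C should add the aryl group of the boronic acid to C2 of the chromone and give 20.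

3. Step 14. The benzylic C2–O1 bond may be hydrogenolysed with opening of ring C, the C4 carbonyl may be reduced, or debenzylation may be slow and force long exposure. The fallback is a non-reductive, Lewis-acid debenzylation that sets out from 21 and comes back at target 22: BCl3 with pentamethylbenzene as benzyl cation scavenger, CH2Cl2, −78 °C. It makes no compound that the list does not hold (entry F0).

**Further compounds**

F1 | step 10 | 2-(allyloxy)-4-(benzyloxy)benzaldehyde | O=Cc1ccc(OCc2ccccc2)cc1OCC=C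
F2 | step 10 | 1-[2-(allyloxy)-4-(benzyloxy)phenyl]-3-[(3S)-8-(benzyloxy)-3-(tert-butyldimethylsilyloxy)-2,2-dimethylchroman-6-yl]prop-2-yn-1-ol | CC1(C)Oc2c(OCc3ccccc3)cc(C#CC(O)c3ccc(OCc4ccccc4)cc3OCC=C)cc2C[C@@H]1O[Si](C)(C)C(C)(C)C
F3 | step 10 | 1-[2-(allyloxy)-4-(benzyloxy)phenyl]-3-[(3S)-8-(benzyloxy)-3-(tert-butyldimethylsilyloxy)-2,2-dimethylchroman-6-yl]prop-2-yn-1-one | CC1(C)Oc2c(OCc3ccccc3)cc(C#CC(=O)c3ccc(OCc4ccccc4)cc3OCC=C)cc2C[C@@H]1O[Si](C)(C)C(C)(C)C
F4 | step 11 | [(3S)-8-(benzyloxy)-3-(tert-butyldimethylsilyloxy)-2,2-dimethylchroman-6-yl]boronic acid | CC1(C)Oc2c(OCc3ccccc3)cc(B(O)O)cc2C[C@@H]1O[Si](C)(C)C(C)(C)C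
F5 | step 11 | (E)-1-[4-(benzyloxy)-2-hydroxyphenyl]-3-(dimethylamino)prop-2-en-1-one | CN(C)/C=C/C(=O)c1ccc(OCc2ccccc2)cc1O
F6 | step 11 | 7-(benzyloxy)-4H-chromen-4-one | O=c1ccoc2cc(OCc3ccccc3)ccc12
F0 | step 14 | none | none
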